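(The data come from a simulation with constants of no real substance.)

A small charge of nucleophile has to serve this flask, 0.0500 M against 0.050 M of electrophile, so we reckon by what becomes of it.

- ochre: electrophile 0.050 M; nucleophile 0.050 M; free base 0.15 M; the very flask that is asked about, followed so far
- flask: electrophile 0.050 M; nucleophile 0.0500 M; free base 0.150 M; time 40 h

ochre run (percent of the electrophile charged)

| time / h | electrophile / % | target / % |
|---|---|---|
| 1.00 | 73.6 | 25.1 |
| 2.00 | 64.3 | 34.8 |
| 5.00 | 52.9 | 49.8 |
| 12.0 | 45.8 | 55.3 |

(scatter of a reading: 1 percentage point)

1. part of the electrophile that has reacted at 40 h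
2. share of free nucleophile in free nucleophile and protonated nucleophile together, at 40 h

- the numbers in the tables scatter with a standard deviation of 1 percentage point
- the earlier runs do not show how much of nucleophile is bound; that part of a forecast is a guess

At 12.0 h this flask reads 55.3 % for the catch, the target made per nucleophile charged. Two extremes can be reckoned in the head. If each target took one further nucleophile out of play, the catch would stop at 0.5. If nucleophile went to the electrophile and nowhere else, the first reading would give a half-life of 2.79 h at these equal charges, and c would reach 81.1 % at 12.0 h and 93.5 % at 40 h. The reading lies just above the first extreme and far below the second, and electrophile fell by 7.1 percentage points between the last two readings. The readings show no stop, so we commit to c above the catch at 40 h; as our own guess, taking the fall still to come to be no larger than that last one, c lies below 62.4 %.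

The forecast gives c as 61 %, above the catch, and fr as 3 %, which it calls “uncertain because binding is inferred only indirectly”.

This flask gives c of 57.1 % and fr of 90.3 %.

    electrophile + nucleophile → acid set free + target (k = 0.318 M⁻¹ min⁻¹)
    nucleophile + acid set free ⇌ protonated nucleophile, settled at all times (K = 350 M⁻¹)
    acid set free + free base ⇌ salt of the base (K = 753 M⁻¹, k = 12.8 M⁻¹ min⁻¹)
    nucleophile ⇌ dormant form (K = 1.07, k = 0.0873 min⁻¹)
    2 nucleophile → self-condensation product (k = 0.435 M⁻¹ min⁻¹)

The catch of this flask is now 57.1 %. The flask has come to rest: at 40.0 h nucleophile, the limiting reagent, stands at 0 % of its charge, less than the 43 % of electrophile. At 400 h c is 57.1 %. Ten times the time still clears a remnant, protonated nucleophile going from 2.58 × 10⁻⁷ M to 0 M, and fr at 40 h is a share within such remnants, 87 points above the forecast.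

For the neighbour with 0.12 M of electrophile, our catch gives c of 23.0 % and a full catch 41.7 %. That neighbour gives 31.7 %, between them, a catch of 76.1 %.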